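**Catalyst gain.** Beta held 2.35 times the catalyst of gamma, yet after 4.00 d it had used left-handed substrate just 1.49 times as fast. Midnight and summer trade catalyst against time, so that gap matters.

common to all: left-handed substrate 0.16 M; right-handed substrate 0.16 M; gas 12 mM (held); added ligand 14 mM
- gamma: catalyst 5.1 mM; run made earlier
- beta: catalyst 12 mM; run made earlier
- midnight: catalyst 8.0 mM; time 8.0 d
- summer: catalyst 4.0 mM; time 25 d

| run | time / d | left-handed product / % | left-handed substrate / % |
|---|---|---|---|
| gamma | 0.625 | 3 | 46 |
| gamma | 1.25 | 5 | 49 |
| gamma | 2.08 | 4 | 43 |
| gamma | 2.50 | 11 | 45 |
| gamma | 3.00 | 14 | 39 |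
| gamma | 4.00 | 16 | 37 |
| beta | 0.333 | 1 | 49 |
| beta | 0.500 | 1 | 47 |
| beta | 0.833 | 6 | 45 |
| beta | 1.67 | 8 | 39 |
| beta | 2.50 | 13 | 38 |
| beta | 4.00 | 19 | 29 |

(readings scatter by 2 percentage points)

- catalyst is single-handed; left-handed substrate and right-handed substrate are mirror images of each other, charged as a racemate, each of them at the stated concentration
- at the start none of the gas is in solution

- which one finishes higher in amount of left-handed product, in percent of the left-handed substrate and right-handed substrate together charged ("neither" within 2 percentage points) (midnight / summer / neither)
- amount of left-handed product at the end, in percent of the left-handed substrate and right-handed substrate together charged, midnight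
- amount of left-handed product at the end, in percent of the left-handed substrate and right-handed substrate together charged, summer

**Main step.** Begin with one step: left-handed substrate, R, goes to left-handed product, P, on the single-handed catalyst. R is half of the charge, so P approaches that ceiling. Freeze k, the pseudo-first-order constant: the logarithm of charged over remaining R, divided by time. Remaining R is taken as the mean of the R reading and the ceiling minus the P reading. Gamma gives 0.0856 d⁻¹. With k proportional to catalyst, midnight reaches 32.9 % and summer 40.7 %.

**Catalyst order.** Now add beta, with k of 0.128 d⁻¹. The apparent order in catalyst, n, is the logarithm of the ratio of the k values over that of the catalyst charges: 0.467, a reading carrying the scatter. Midnight's k becomes 0.106 d⁻¹ and summer's 0.0764 d⁻¹. Midnight drops to 28.5 %, while summer, with the larger product of k and time, rises to 42.6 %.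

**Late start.** Last comes the gas, absent at the start. Gamma's k gives 2.60 % at 0.625 d, and the reading is 3 %, but with a scatter of 2 percentage points that reading neither shows a lag nor excludes one, so this reckoning makes no correction for it. Summer still assumes a frozen k out to 25 d, far past the readings.

**Forecast.** The forecast, reasoning that “Rate therefore rises less than proportionally with catalyst”, names summer, with 43 % for summer and 31 % for midnight, the latter above this reckoning.

**Result.** Midnight ends at 29.4 % and summer at 41.3 %, so the higher flask is summer.

    gas ⇌ reagent, rate k1*(csat - [reagent]) (kL = 0.200 h⁻¹)
    reagent ⇌ dormant form (K = 180, k = 0.0340 h⁻¹)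
    reagent + catalyst + left-handed substrate → catalyst + left-handed product (k = 110 M⁻² h⁻¹)
    catalyst + added ligand ⇌ idle complex, settled at all times (K = 23.0 M⁻¹)
    reagent + catalyst + right-handed substrate → catalyst + right-handed product (k = 56.0 M⁻² h⁻¹)

**Second flask.** Midnight's k stayed nearly frozen: R stood at 33.2 % after 4.00 d and 20.6 % after 8.0 d, giving 0.102 d⁻¹ and then 0.111 d⁻¹. A neighbour of midnight holds 0.020 M catalyst, more than beta. Scaling midnight's end value by n predicts 37.2 % of left-handed product for it. That neighbour gives 41.2 %.

The readings were generated by integration for substances that don't exist; noise was put on by code.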